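**Plan**
- Retrosynthesis cuts both ester O–C(sp3) bonds of the 20-membered 1,11-dioxacycloicosatetraenedione ring (O1–C20 and O11–C10), which the C2 axis makes identical, to give one hydroxy acid monomer. The monomer is then cut at C5–C6 (sp2–sp3), at C2=C3, at C8–C9 and at the oxazole ring.
- Enabling feature: C10 and C20 are secondary sp3 carbinol carbons open to SN2 attack by an acidic α-methyl dienoic carboxylate. The stiff (Z,Z)-diene C3–C6 together with the ester should make the 10-membered monolide strained, so head-to-tail dimerisation followed by 20-membered closure is expected to be preferred.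
- Forward: oxazole (van Leusen), aldehyde, anti-crotylboration, B-alkyl Suzuki coupling with a (2Z,4Z)-iododienoate, saponification. The only macrocycle arises last, in a Mitsunobu cyclodimerisation whose second displacement closes the ring.
- Stereochemistry: the methyl and carbinol centres come from one reagent-controlled (E)-crotylboration (anti). Each carbinol is then inverted to R in the Mitsunobu step (anti becomes syn). 2Z comes from a Still–Gennari olefination, 4Z from ethyl (Z)-3-iodoacrylate carried with retention.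

Key step: step 8

Assumption: both starting materials and all reagents, among them (+)-B-methoxydiisopinocampheylborane (from (−)-α-pinene) and ethyl 2-[bis(2,2,2-trifluoroethoxy)phosphoryl]propanoate, are taken as purchasable. Chain locants C1 to C10 are those of the decadienoic acid; ring locants are those of the target.

**Step 1**
Reactants: 1 3-[(tert-butyldimethylsilyl)oxy]propanal
Product: 2 5-{2-[(tert-butyldimethylsilyl)oxy]ethyl}-1,3-oxazole
Conditions: TosMIC, K2CO3, MeOH, 65 °C
Reagents that add atoms: p-toluenesulfonylmethyl isocyanide (TosMIC), Cc1ccc(cc1)S(=O)(=O)C[N+]#[C-]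
Why: van Leusen oxazole synthesis: deprotonated TosMIC adds to the aldehyde, the alkoxide closes onto the isocyanide carbon and the 4-tosyl-oxazoline loses p-toluenesulfinate, so the aldehyde carbon becomes C5 of a 5-monosubstituted oxazole, and the fast addition should outrun β-elimination of the silyloxy group.

**Step 2**
Reactants: 2 5-{2-[(tert-butyldimethylsilyl)oxy]ethyl}-1,3-oxazole
Product: 3 2-(1,3-oxazol-5-yl)ethan-1-ol
Conditions: Bu4NF, THF, 0 °C to rt
Reagents that add atoms: none
Why: fluoride-driven cleavage of the primary silyl ether (strong Si–F bond) should free the alcohol without touching the oxazole.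

**Step 3**
Reactants: 3 2-(1,3-oxazol-5-yl)ethan-1-ol
Product: 4 2-(1,3-oxazol-5-yl)acetaldehyde
Conditions: Dess–Martin periodinane, CH2Cl2, 0 °C to rt; crude aldehyde used at once
Reagents that add atoms: none
Why: the Dess–Martin oxidation is mild and stops at the aldehyde, which matters because this heteroarylacetaldehyde is enolisable and is therefore carried on without purification.

**Step 4**
Reactants: 4 2-(1,3-oxazol-5-yl)acetaldehyde
Product: 5 (2S,3R)-3-methyl-1-(1,3-oxazol-5-yl)pent-4-en-2-ol
Conditions: trans-2-butene, KOt-Bu, n-BuLi, THF, −78 to −45 °C; (+)-Ipc2BOMe, −78 °C; BF3·OEt2; then 4, −78 °C; NaOH, H2O2, 0 °C to rt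
Reagents that add atoms: trans-2-butene, C/C=C/C
Why: Brown crotylboration: the (E)-crotylborane adds through a closed six-membered chair (Zimmerman–Traxler) transition state, so the E geometry gives the anti relation of C2–OH and C3–CH3, and the isopinocampheyl groups derived from (−)-α-pinene should direct the crotyl group to the Re face of the aldehyde, which sets (2S,3R).

**Step 5**
Reactants: 6 ethyl (2Z)-3-iodoprop-2-enoate
Product: 8 ethyl (2Z,4Z)-5-iodo-2-methylpenta-2,4-dienoate, via (2Z)-3-iodoprop-2-enal 7 (not isolated)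
Conditions: i-Bu2AlH, CH2Cl2, −78 °C; cold solution of 7 added to (CF3CH2O)2P(O)CH(CH3)CO2Et, KN(SiMe3)2, 18-crown-6, THF, −78 °C
Reagents that add atoms: ethyl 2-[bis(2,2,2-trifluoroethoxy)phosphoryl]propanoate, CCOC(=O)C(C)P(=O)(OCC(F)(F)F)OCC(F)(F)F
Why: reduction with i-Bu2AlH at −78 °C stops at the aldehyde through the stable aluminium hemiacetal, and the Still–Gennari variant of the Horner–Wadsworth–Emmons olefination, with fast irreversible collapse of the kinetic adduct, should give the 2Z trisubstituted ester while the Z iodoalkene of 6 is kept at low temperature.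

**Step 6**
Reactants: 5 (2S,3R)-3-methyl-1-(1,3-oxazol-5-yl)pent-4-en-2-ol; 8 ethyl (2Z,4Z)-5-iodo-2-methylpenta-2,4-dienoate
Product: 10 ethyl (2Z,4Z,8R,9S)-9-hydroxy-2,8-dimethyl-10-(1,3-oxazol-5-yl)deca-2,4-dienoate, via B-alkyl-9-BBN borane 9 (not isolated)
Conditions: 9-BBN (2.2 equiv), THF, 0 °C to rt; then 8, Pd(dppf)Cl2 (5 mol %), AsPh3, Cs2CO3, DMF/H2O, rt, dark
Reagents that add atoms: 9-borabicyclo[3.3.1]nonane, B1C2CCCC1CCC2 (its boron and ring stay only in 9; only its hydrogen remains in 10)
Why: anti-Markovnikov hydroboration of the terminal alkene followed by B-alkyl Suzuki–Miyaura coupling, in which oxidative addition of the Z-alkenyl iodide to zerovalent palladium and reductive elimination both go with retention, should join C5 to C6 without touching either double-bond geometry or the stereocentres, the excess borane covering the free hydroxyl.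

**Step 7**
Reactants: 10 ethyl (2Z,4Z,8R,9S)-9-hydroxy-2,8-dimethyl-10-(1,3-oxazol-5-yl)deca-2,4-dienoate
Product: 11 (2Z,4Z,8R,9S)-9-hydroxy-2,8-dimethyl-10-(1,3-oxazol-5-yl)deca-2,4-dienoic acid
Conditions: LiOH, THF/MeOH/H2O, rt; then aq. HCl to pH 4
Reagents that add atoms: lithium hydroxide, [Li+].[OH-]
Why: saponification at room temperature gives the carboxylate, which is no longer a conjugate acceptor, so the (2Z,4Z)-diene and both stereocentres should be kept.

**Step 8**
Reactants: 11 (2Z,4Z,8R,9S)-9-hydroxy-2,8-dimethyl-10-(1,3-oxazol-5-yl)deca-2,4-dienoic acid (two molecules)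
Product: 13 (3Z,5Z,9R,10R,13Z,15Z,19R,20R)-3,9,13,19-tetramethyl-10,20-bis(1,3-oxazol-5-ylmethyl)-1,11-dioxacycloicosa-3,5,13,15-tetraene-2,12-dione, via linear dimer hydroxy acid 12 (not isolated)
Conditions: PPh3, DIAD, toluene/THF, −20 °C to rt, 0.02 M in 11 (acid added to the preformed betaine)
Reagents that add atoms: none
Why: PPh3 and DIAD form a betaine that is protonated by the dienoic acid and turns the C9 hydroxyl into an alkoxyphosphonium ion; the carboxylate of a second molecule displaces triphenylphosphine oxide in an SN2 step to give linear dimer 12, whose remaining carboxylate and activated carbinol then join in the same way. The closest known reaction type is the Mitsunobu macrolactonisation of ω-hydroxy acids, including its head-to-tail cyclodimerisation to macrodiolides. The single ring, the 20-membered dioxacycloicosane, closes in a 20-exo-tet mode, the leaving oxygen lying outside the ring being formed. Both ester-bearing stereocentres (C10 and C20 of 13) arise by inversion of the (9S) carbinols fixed in step 4, so each becomes R and the anti relation to the neighbouring methyl turns into the syn relation of the target. The step needs dimerisation to win over self-closure of the monomer and over further chain growth, and substitution to win over elimination: the four contiguous sp2 carbons of the (2Z,4Z)-diene plus the ester should make the 10-membered monolide strained, so at about 0.02 M the bimolecular esterification should come first and the unstrained 20-membered closure second, while the weakly basic carboxylate at low temperature should keep E2 toward the 5-alkenyl oxazole minor.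

**Compound list**
1 | 3-[(tert-butyldimethylsilyl)oxy]propanal | O=CCCO[Si](C)(C)C(C)(C)C | starting material
2 | 5-{2-[(tert-butyldimethylsilyl)oxy]ethyl}-1,3-oxazole | CC(C)(C)[Si](C)(C)OCCc1cnco1 | intermediate
3 | 2-(1,3-oxazol-5-yl)ethan-1-ol | OCCc1cnco1 | intermediate
4 | 2-(1,3-oxazol-5-yl)acetaldehyde | O=CCc1cnco1 | intermediate
5 | (2S,3R)-3-methyl-1-(1,3-oxazol-5-yl)pent-4-en-2-ol | C=C[C@@H](C)[C@@H](O)Cc1cnco1 | intermediate
6 | ethyl (2Z)-3-iodoprop-2-enoate | CCOC(=O)/C=C\I | starting material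
7 | (2Z)-3-iodoprop-2-enal | O=C/C=C\I | intermediate
8 | ethyl (2Z,4Z)-5-iodo-2-methylpenta-2,4-dienoate | CCOC(=O)/C(C)=C\C=C/I | intermediate
9 | (2S,3R)-5-(9-borabicyclo[3.3.1]nonan-9-yl)-3-methyl-1-(1,3-oxazol-5-yl)pentan-2-ol | B1(CC[C@@H](C)[C@@H](O)Cc3cnco3)C2CCCC1CCC2 | intermediate
10 | ethyl (2Z,4Z,8R,9S)-9-hydroxy-2,8-dimethyl-10-(1,3-oxazol-5-yl)deca-2,4-dienoate | CCOC(=O)/C(C)=C\C=C/CC[C@@H](C)[C@@H](O)Cc1cnco1 | intermediate
11 | (2Z,4Z,8R,9S)-9-hydroxy-2,8-dimethyl-10-(1,3-oxazol-5-yl)deca-2,4-dienoic acid | OC(=O)/C(C)=C\C=C/CC[C@@H](C)[C@@H](O)Cc1cnco1 | intermediate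
12 | (2Z,4Z,8R,9R)-9-{[(2Z,4Z,8R,9S)-9-hydroxy-2,8-dimethyl-10-(1,3-oxazol-5-yl)deca-2,4-dienoyl]oxy}-2,8-dimethyl-10-(1,3-oxazol-5-yl)deca-2,4-dienoic acid | OC(=O)/C(C)=C\C=C/CC[C@@H](C)[C@@H](Cc1cnco1)OC(=O)/C(C)=C\C=C/CC[C@@H](C)[C@@H](O)Cc1cnco1 | intermediate
13 | (3Z,5Z,9R,10R,13Z,15Z,19R,20R)-3,9,13,19-tetramethyl-10,20-bis(1,3-oxazol-5-ylmethyl)-1,11-dioxacycloicosa-3,5,13,15-tetraene-2,12-dione | C/C1=C/C=C\CC[C@@H](C)[C@@H](Cc2cnco2)OC(=O)/C(C)=C\C=C/CC[C@@H](C)[C@@H](Cc2cnco2)OC1=O | target

**Totals**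
Total step count: 8. Longest linear sequence: 7 steps (steps 1 to 4 and 6 to 8, from 1); step 5 is a one-step branch.

**Steps most likely to fail**

Step 8. The activated monomer may close on itself to the 10-membered lactone, the chain may grow past the dimer, the alkoxyphosphonium ion may eliminate toward the conjugated alkenyl oxazole, or participation by the oxazole π system may erode the inversion. The fallback builds the dimer stepwise; it sets out from 10 and 11 and comes back at 12. Acid 11 is alkylated at the carboxylate (allyl bromide, KHCO3, DMF) to the allyl ester F1. Ester 10 is silylated (TBSOTf, 2,6-lutidine) to the silyl ether F2 and saponified (LiOH) to the silyloxy acid F3. An intermolecular Mitsunobu esterification of F1 with F3 (PPh3, DIAD, 0.2 M) should give, with inversion at the carbinol of F1, the protected linear dimer F4. Pd(PPh3)4 with morpholine removes the allyl group to give the acid F5, and HF·pyridine removes the silyl group to give 12, now isolated. Compound 12 is then closed to 13 under the conditions of step 8 at high dilution (slow addition, about 0.001 M), where only the 20-membered closure is left to it.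

Step 4. The heteroarylacetaldehyde may enolise and condense with itself before the C–C bond forms, and binding of the oxazole nitrogen to boron may weaken face selection. The fallback sets the stereocentres before the oxazole exists; it sets out from 1 and comes back at 5. The crotylborane of step 4 is added to the robust aldehyde 1 to give the homoallylic alcohol F6. TBSOTf with 2,6-lutidine gives the bis-silyl ether F7, and HF·pyridine with pyridine in THF at 0 °C frees only the primary alcohol F8. Dess–Martin oxidation gives the β-silyloxy aldehyde F9, the van Leusen reaction (TosMIC, K2CO3, MeOH) gives the silylated oxazole F10, and Bu4NF gives 5.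

Step 5. The iodo-enal may isomerise from Z to E before olefination, may be lost through its volatility, and the new trisubstituted double bond may form with incomplete Z selectivity. The fallback couples first and olefinates later on a non-volatile enal; it sets out from 5 and 6 and comes back at 10. Alcohol 5 is protected (Et3SiCl, imidazole) as the silyl ether F11, so that no hydroxyl can add to the later enal. Hydroboration with 9-BBN gives the borane F12, which is coupled with 6 (Pd(dppf)Cl2, AsPh3, Cs2CO3) to the Z-enoate F13. i-Bu2AlH reduces this to the Z-allylic alcohol F14, and buffered Dess–Martin oxidation gives the Z-enal F15. The Still–Gennari olefination of step 5 then gives the silylated dienoate F16, and HF·pyridine gives 10.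

**Further compounds**
F1 | step 8 | prop-2-en-1-yl (2Z,4Z,8R,9S)-9-hydroxy-2,8-dimethyl-10-(1,3-oxazol-5-yl)deca-2,4-dienoate | C=CCOC(=O)/C(C)=C\C=C/CC[C@@H](C)[C@@H](O)Cc1cnco1
F2 | step 8 | ethyl (2Z,4Z,8R,9S)-9-[(tert-butyldimethylsilyl)oxy]-2,8-dimethyl-10-(1,3-oxazol-5-yl)deca-2,4-dienoate | CCOC(=O)/C(C)=C\C=C/CC[C@@H](C)[C@@H](O[Si](C)(C)C(C)(C)C)Cc1cnco1
F3 | step 8 | (2Z,4Z,8R,9S)-9-[(tert-butyldimethylsilyl)oxy]-2,8-dimethyl-10-(1,3-oxazol-5-yl)deca-2,4-dienoic acid | OC(=O)/C(C)=C\C=C/CC[C@@H](C)[C@@H](O[Si](C)(C)C(C)(C)C)Cc1cnco1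
F4 | step 8 | prop-2-en-1-yl (2Z,4Z,8R,9R)-9-{[(2Z,4Z,8R,9S)-9-[(tert-butyldimethylsilyl)oxy]-2,8-dimethyl-10-(1,3-oxazol-5-yl)deca-2,4-dienoyl]oxy}-2,8-dimethyl-10-(1,3-oxazol-5-yl)deca-2,4-dienoate | C=CCOC(=O)/C(C)=C\C=C/CC[C@@H](C)[C@@H](Cc1cnco1)OC(=O)/C(C)=C\C=C/CC[C@@H](C)[C@@H](O[Si](C)(C)C(C)(C)C)Cc1cnco1
F5 | step 8 | (2Z,4Z,8R,9R)-9-{[(2Z,4Z,8R,9S)-9-[(tert-butyldimethylsilyl)oxy]-2,8-dimethyl-10-(1,3-oxazol-5-yl)deca-2,4-dienoyl]oxy}-2,8-dimethyl-10-(1,3-oxazol-5-yl)deca-2,4-dienoic acid | OC(=O)/C(C)=C\C=C/CC[C@@H](C)[C@@H](Cc1cnco1)OC(=O)/C(C)=C\C=C/CC[C@@H](C)[C@@H](O[Si](C)(C)C(C)(C)C)Cc1cnco1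
F6 | step 4 | (3S,4R)-1-[(tert-butyldimethylsilyl)oxy]-4-methylhex-5-en-3-ol | C=C[C@@H](C)[C@@H](O)CCO[Si](C)(C)C(C)(C)C
F7 | step 4 | (3R,4S)-4,6-bis[(tert-butyldimethylsilyl)oxy]-3-methylhex-1-ene | C=C[C@@H](C)[C@@H](O[Si](C)(C)C(C)(C)C)CCO[Si](C)(C)C(C)(C)C
F8 | step 4 | (3S,4R)-3-[(tert-butyldimethylsilyl)oxy]-4-methylhex-5-en-1-ol | C=C[C@@H](C)[C@@H](O[Si](C)(C)C(C)(C)C)CCO
F9 | step 4 | (3S,4R)-3-[(tert-butyldimethylsilyl)oxy]-4-methylhex-5-enal | C=C[C@@H](C)[C@@H](O[Si](C)(C)C(C)(C)C)CC=O
F10 | step 4 | 5-{(2S,3R)-2-[(tert-butyldimethylsilyl)oxy]-3-methylpent-4-en-1-yl}-1,3-oxazole | C=C[C@@H](C)[C@@H](O[Si](C)(C)C(C)(C)C)Cc1cnco1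
F11 | step 5 | 5-{(2S,3R)-3-methyl-2-[(triethylsilyl)oxy]pent-4-en-1-yl}-1,3-oxazole | C=C[C@@H](C)[C@@H](O[Si](CC)(CC)CC)Cc1cnco1
F12 | step 5 | 5-{(2S,3R)-5-(9-borabicyclo[3.3.1]nonan-9-yl)-3-methyl-2-[(triethylsilyl)oxy]pentyl}-1,3-oxazole | B1(CC[C@@H](C)[C@@H](O[Si](CC)(CC)CC)Cc3cnco3)C2CCCC1CCC2
F13 | step 5 | ethyl (2Z,6R,7S)-6-methyl-8-(1,3-oxazol-5-yl)-7-[(triethylsilyl)oxy]oct-2-enoate | CCOC(=O)/C=C\CC[C@@H](C)[C@@H](O[Si](CC)(CC)CC)Cc1cnco1
F14 | step 5 | (2Z,6R,7S)-6-methyl-8-(1,3-oxazol-5-yl)-7-[(triethylsilyl)oxy]oct-2-en-1-ol | OC/C=C\CC[C@@H](C)[C@@H](O[Si](CC)(CC)CC)Cc1cnco1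
F15 | step 5 | (2Z,6R,7S)-6-methyl-8-(1,3-oxazol-5-yl)-7-[(triethylsilyl)oxy]oct-2-enal | O=C/C=C\CC[C@@H](C)[C@@H](O[Si](CC)(CC)CC)Cc1cnco1
F16 | step 5 | ethyl (2Z,4Z,8R,9S)-2,8-dimethyl-10-(1,3-oxazol-5-yl)-9-[(triethylsilyl)oxy]deca-2,4-dienoate | CCOC(=O)/C(C)=C\C=C/CC[C@@H](C)[C@@H](O[Si](CC)(CC)CC)Cc1cnco1
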